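**Retrosynthetic overview**
1. The usual first idea (carvone with its carbonyl as C9, then cuprate addition/enolate alkylation, or a Diels–Alder ring construction) is set aside; C5, C10 and C1 are instead set together in one radical–polar crossover cascade.
2. Target ⇐ α-methylenation of a C15 lactol (masked as a cis-fused ethyl acetal on O6) ⇐ C9 methacrylate and oxirane (from a chlorohydrin) ⇐ hydroxyl-directed C9 reduction ⇐ oxidative lactonization of a C12 acrylic acid onto C8.
3. Key step: γ-(iodoacetal)oxy enone + Et3B/O2 + ClCH2CHO gives 5-exo radical cyclization (C4–C5), a boron enolate, then aldol (C10–C1).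
4. The γ-oxygenated enone ⇐ (S)-carvone by α′-silyloxylation and Wharton 1,3-carbonyl transposition; the carbocycle and C7 come from the chiral pool.
5. Ring order: carbocycle (carvone) → tetrahydrofuran acetal (cascade) → γ-lactone → oxirane; the acetal ring is opened in the last two steps.

Assumption: the target is taken as the open γ-hydroxy enal drawn in the SMILES; its five-membered hemiacetal tautomer is regarded as the same compound.

Naming note: locants C1–C15 are those of the target (ring C5–C10; C14 = methyl on C10; C1–C2 = oxirane; C4(=C3)–C15 = acrolein unit; C11(=C13)–C12 = lactone unit). α is the ring face carrying the C7 side chain, β the opposite face.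

**Step 1**
Reactants: 1 (S)-(+)-carvone
Product: 3 (5R,6R)-6-[(tert-butyldimethylsilyl)oxy]-2-methyl-5-(prop-1-en-2-yl)cyclohex-2-en-1-one, via silyl dienol ether 2 (not isolated)
Conditions: LiN(i-Pr)2, THF, −78 °C; TBSOTf, −78 to 0 °C; then mCPBA, NaHCO3, CH2Cl2, −20 °C
Reagents that add atoms: tert-butyldimethylsilyl triflate CC(C)(C)[Si](C)(C)OS(=O)(=O)C(F)(F)F; mCPBA OOC(=O)c1cccc(Cl)c1
Why: Kinetic α′-deprotonation gives the cross-conjugated silyl dienol ether, and its Rubottom oxidation (epoxidation anti to the C7 isopropenyl group, then 1,4-silyl shift) sets C6 with the silyloxy group on the β face.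

**Step 2**
Reactants: 3 silyloxy enone
Product: 4 epoxy ketone (oxirane oxygen on the β face across C9–C10)
Conditions: 30% H2O2, NaOH (0.3 equiv), MeOH, 0 °C
Reagents that add atoms: hydrogen peroxide OO
Why: Weitz–Scheffer nucleophilic epoxidation of the enone, with hydroperoxide adding to C9 anti to the isopropenyl group; the oxirane configuration is erased again in steps 3 and 4.

**Step 3**
Reactants: 4 epoxy ketone
Product: 5 (1S,4S,5R)-4-[(tert-butyldimethylsilyl)oxy]-2-methyl-5-(prop-1-en-2-yl)cyclohex-2-en-1-ol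
Conditions: N2H4·H2O, AcOH (cat.), MeOH, 0 °C to rt
Reagents that add atoms: none
Why: Wharton transposition: the epoxy hydrazone fragments with loss of N2, moving oxygen from C5 to C9 and the alkene to C5=C10 without touching C6 or C7.

**Step 4**
Reactants: 5 allylic alcohol
Product: 6 (4S,5R)-4-[(tert-butyldimethylsilyl)oxy]-2-methyl-5-(prop-1-en-2-yl)cyclohex-2-en-1-one
Conditions: MnO2, CH2Cl2, rt
Reagents that add atoms: none
Why: Chemoselective MnO2 oxidation of the secondary allylic alcohol gives the transposed enone, in which the C6 oxygen now sits at the γ-position.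

**Step 5**
Reactants: 6 silyloxy enone
Product: 7 (4S,5R)-4-hydroxy-2-methyl-5-(prop-1-en-2-yl)cyclohex-2-en-1-one
Conditions: HF·pyridine, pyridine, THF, 0 °C to rt
Reagents that add atoms: none
Why: Fluoride-mediated desilylation under non-basic conditions frees the C6 hydroxyl without isomerizing the base-sensitive γ-hydroxy enone.

**Step 6**
Reactants: 7 γ-hydroxy enone; 8 ethyl vinyl ether
Product: 9 (4S,5R)-4-(1-ethoxy-2-iodoethoxy)-2-methyl-5-(prop-1-en-2-yl)cyclohex-2-en-1-one (both acetal epimers)
Conditions: NIS, CH2Cl2, −40 to 0 °C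
Reagents that add atoms: N-iodosuccinimide O=C1CCC(=O)N1I
Why: Iodoacetalization (Ueno–Stork precursor formation): iodonium activation of the enol ether and capture of the oxocarbenium ion by the C6 alcohol; the acetal carbon is an inconsequential epimer mixture.

**Step 7**
Reactants: 9 iodoacetal; 10 chloroacetaldehyde
Product: 12 bicyclic chlorohydrin ketone (C9 ketone; C5β–C4H2–C15H(OEt)–O–C6β cis-fused acetal; C10 β-CH3 and α-[(1S)-2-chloro-1-hydroxyethyl]; C7 α-isopropenyl), via boron enolate 11 (not isolated)
Conditions: Et3B (2 equiv), air (trace O2), toluene, −78 to −20 °C; pH 7 buffer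
Reagents that add atoms: none
Why: Proposed new method: an ethyl radical abstracts iodine, the alkyl radical closes 5-exo onto enone carbon C5 from the β face fixed by the C6–O tether (cis ring fusion, sets C5), the α-keto radical at C10 is captured by Et3B as a boron enolate, and this enolate adds to chloroacetaldehyde anti to the new C5–C4 bond through a Zimmerman–Traxler chair (methyl cis to O–B, CH2Cl equatorial), setting C10 (C1 unit α, methyl β) and C1 (S); the closest known reactions are the Ueno–Stork haloacetal radical cyclization and the Et3B-mediated radical conjugate addition–aldol coupling of alkyl iodides, enones and aldehydes.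

**Step 8**
Reactants: 12 bicyclic chlorohydrin ketone
Product: 13 allylic alcohol (as 12 with C7 substituent 3-hydroxyprop-1-en-2-yl)
Conditions: SeO2 (0.5 equiv), t-BuOOH, CH2Cl2, rt
Reagents that add atoms: tert-butyl hydroperoxide CC(C)(C)OO
Why: Selenium dioxide allylic oxidation (ene reaction then [2,3]-sigmatropic shift) of the only alkene left, the isopropenyl group, at its methyl carbon C12.

**Step 9**
Reactants: 13 allylic alcohol
Product: 15 acrylic acid (as 12 with C7 substituent 1-carboxyethenyl), via enal 14 (not isolated)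
Conditions: TEMPO (cat.), PhI(OAc)2, CH2Cl2, rt; then NaClO2, NaH2PO4, 2-methyl-2-butene, t-BuOH/H2O, 0 °C
Reagents that add atoms: sodium chlorite [Na+].[O-]Cl=O
Why: TEMPO/PhI(OAc)2 oxidizes the primary allylic alcohol in preference to the hindered secondary C1 alcohol, and Pinnick oxidation takes the enal to the acid without touching ketone, acetal or chlorohydrin.

**Step 10**
Reactants: 15 acrylic acid
Product: 17 cis-fused keto lactone (α-methylene-γ-butyrolactone with C7α–C11 and C8α–O; C9 ketone; rest as 12), via iodo keto acid 16 (not isolated)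
Conditions: Bu4NI (10 mol %), t-BuOOH, EtOAc, 40 °C
Reagents that add atoms: none
Why: Hypoiodite-catalysed oxidative α-acyloxylation (oxylactonization) of the δ-keto acid: the C8 iodide on the β face (anti to the C7 side chain) is displaced with inversion by the carboxylate in a 5-exo-tet SN2 reaction, which can only close the cis-fused γ-lactone and so places the C8 oxygen on the α face.

**Step 11**
Reactants: 17 keto lactone
Product: 18 diol (as 17 with C9 α-OH)
Conditions: Me4NBH(OAc)3, MeCN/AcOH, −30 °C
Reagents that add atoms: none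
Why: Evans–Saksena hydroxyl-directed reduction: the borohydride bound to the C1 hydroxyl delivers hydride intramolecularly to the β face of the C9 ketone, giving the 1,3-anti diol, which is the C9 α-alcohol (cis to the lactone oxygen).

**Step 12**
Reactants: 18 diol
Product: 19 epoxy alcohol (as 18 with the chlorohydrin closed to the (S)-oxirane C1–C2)
Conditions: KN(SiMe3)2 (1.0 equiv), THF, −78 to −30 °C
Reagents that add atoms: none
Why: Intramolecular Williamson etherification (3-exo-tet) of the chlorohydrin alkoxide closes the oxirane with retention at C1, and one equivalent of base at low temperature keeps this ahead of tetrahydrofuran formation from O9 and spares the α-methylene lactone.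

**Step 13**
Reactants: 19 epoxy alcohol; 20 methacrylic anhydride
Product: 21 C9 methacrylate (ethyl acetal still in place)
Conditions: DMAP, Et3N, CH2Cl2, rt to 40 °C
Reagents that add atoms: none
Why: DMAP-catalysed acyl transfer to the only free hydroxyl, the hindered C9 alcohol, with retention of configuration.

**Step 14**
Reactants: 21 methacrylate acetal
Product: 22 lactol (C15 hemiacetal with O6, in equilibrium with the open C6-hydroxy C15-aldehyde)
Conditions: PPTS (cat.), acetone/H2O (4:1), 40 °C
Reagents that add atoms: water O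
Why: Mild acid-catalysed hydrolysis of the mixed cyclic acetal through its oxocarbenium ion; the esters, the lactone and the hindered terminal oxirane tolerate PPTS.

**Step 15**
Reactants: 22 lactol
Product: 24 target CNP0124638.3, via Mannich base 23 (not isolated)
Conditions: CH2=NMe2+ I−, Et3N, CH2Cl2, rt
Reagents that add atoms: N,N-dimethylmethyleneiminium iodide (Eschenmoser's salt) C=[N+](C)C.[I-]
Why: Mannich reaction of the open-chain aldehyde enol with Eschenmoser's salt, then β-elimination of dimethylamine (α-methylenation of an aldehyde), installs C3 as the exocyclic methylene without creating or disturbing a stereocenter.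

**Compound list**
1 | (S)-(+)-carvone, (5S)-2-methyl-5-(prop-1-en-2-yl)cyclohex-2-en-1-one | CC1=CC[C@@H](CC1=O)C(C)=C | starting material
2 | tert-butyldimethyl{[(3S)-6-methyl-3-(prop-1-en-2-yl)cyclohexa-1,5-dien-1-yl]oxy}silane (kinetic silyl dienol ether of 1) | CC1=CC[C@H](C(C)=C)C=C1O[Si](C)(C)C(C)(C)C | intermediate
3 | (5R,6R)-6-[(tert-butyldimethylsilyl)oxy]-2-methyl-5-(prop-1-en-2-yl)cyclohex-2-en-1-one (silyloxy trans to isopropenyl) | CC1=CC[C@H](C(C)=C)[C@@H](O[Si](C)(C)C(C)(C)C)C1=O | intermediate
4 | 2,3-epoxide of 3, oxirane oxygen on the β face (trans to isopropenyl) | O1[C@H]2C[C@H](C(C)=C)[C@@H](O[Si](C)(C)C(C)(C)C)C(=O)[C@@]12C | intermediate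
5 | (1S,4S,5R)-4-[(tert-butyldimethylsilyl)oxy]-2-methyl-5-(prop-1-en-2-yl)cyclohex-2-en-1-ol | O[C@H]1C[C@H](C(C)=C)[C@@H](O[Si](C)(C)C(C)(C)C)C=C1C | intermediate
6 | (4S,5R)-4-[(tert-butyldimethylsilyl)oxy]-2-methyl-5-(prop-1-en-2-yl)cyclohex-2-en-1-one | O=C1C[C@H](C(C)=C)[C@@H](O[Si](C)(C)C(C)(C)C)C=C1C | intermediate
7 | (4S,5R)-4-hydroxy-2-methyl-5-(prop-1-en-2-yl)cyclohex-2-en-1-one | O=C1C[C@H](C(C)=C)[C@@H](O)C=C1C | intermediate
8 | ethyl vinyl ether | C=COCC | starting material
9 | (4S,5R)-4-(1-ethoxy-2-iodoethoxy)-2-methyl-5-(prop-1-en-2-yl)cyclohex-2-en-1-one, both acetal epimers | O=C1C[C@H](C(C)=C)[C@@H](OC(OCC)CI)C=C1C | intermediate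
10 | chloroacetaldehyde | O=CCCl | starting material
11 | diethylboron enolate (C9–O–BEt2, C9=C10) of the cis-fused bicyclic ethyl acetal (C5β–C4, C6β–O; C7 α-isopropenyl) | CCB(CC)OC1C[C@H](C(C)=C)[C@H]2OC(OCC)C[C@H]2C(C)=1 | intermediate
12 | C9 ketone with β-face cis-fused cyclic ethyl acetal C6–O–C15H(OEt)–C4H2–C5; C10 β-methyl and α-[(1S)-2-chloro-1-hydroxyethyl]; C7 α-isopropenyl | O=C1C[C@H](C(C)=C)[C@H]2OC(OCC)C[C@H]2[C@]1(C)[C@H](O)CCl | intermediate
13 | as 12, C7 substituent 3-hydroxyprop-1-en-2-yl | O=C1C[C@H](C(=C)CO)[C@H]2OC(OCC)C[C@H]2[C@]1(C)[C@H](O)CCl | intermediate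
14 | as 12, C7 substituent 3-oxoprop-1-en-2-yl (enal) | O=C1C[C@H](C(=C)C=O)[C@H]2OC(OCC)C[C@H]2[C@]1(C)[C@H](O)CCl | intermediate
15 | as 12, C7 substituent 1-carboxyethenyl (acrylic acid) | O=C1C[C@H](C(=C)C(=O)O)[C@H]2OC(OCC)C[C@H]2[C@]1(C)[C@H](O)CCl | intermediate
16 | as 15 with iodine at C8 on the β face | O=C1[C@@H](I)[C@H](C(=C)C(=O)O)[C@H]2OC(OCC)C[C@H]2[C@]1(C)[C@H](O)CCl | intermediate
17 | keto lactone: cis-fused α-methylene-γ-butyrolactone (C7α–C11, C8α–O), C9 ketone, rest as 12 | O=C1[C@@H]2OC(=O)C(=C)[C@@H]2[C@H]3OC(OCC)C[C@H]3[C@]1(C)[C@H](O)CCl | intermediate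
18 | as 17 with C9 α-hydroxyl (1,3-anti to the C1 hydroxyl) | O[C@@H]1[C@@H]2OC(=O)C(=C)[C@@H]2[C@H]3OC(OCC)C[C@H]3[C@]1(C)[C@H](O)CCl | intermediate
19 | as 18 with the chlorohydrin closed to the (S)-oxirane C1–C2 | O[C@@H]1[C@@H]2OC(=O)C(=C)[C@@H]2[C@H]3OC(OCC)C[C@H]3[C@]1(C)[C@H]1CO1 | intermediate
20 | methacrylic anhydride | CC(=C)C(=O)OC(=O)C(C)=C | starting material
21 | C9 methacrylate of 19 | C=C(C)C(=O)O[C@@H]1[C@@H]2OC(=O)C(=C)[C@@H]2[C@H]3OC(OCC)C[C@H]3[C@]1(C)[C@H]1CO1 | intermediate
22 | lactol: 21 with OEt replaced by OH | C=C(C)C(=O)O[C@@H]1[C@@H]2OC(=O)C(=C)[C@@H]2[C@H]3OC(O)C[C@H]3[C@]1(C)[C@H]1CO1 | intermediate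
23 | Mannich base: open C6-hydroxy C15-aldehyde with CH2NMe2 on C4 (C4 epimers) | C=C(C)C(=O)O[C@@H]1[C@@H]2OC(=O)C(=C)[C@@H]2[C@@H](O)[C@@H](C(CN(C)C)C=O)[C@]1(C)[C@H]1CO1 | intermediate
24 | CNP0124638.3 | C=C(C)C(=O)O[C@@H]1[C@@H]2OC(=O)C(=C)[C@@H]2[C@@H](O)[C@@H](C(=C)C=O)[C@]1(C)[C@H]1CO1 | target

**Step count and risks**
Total steps: 15. Longest linear sequence: 15 steps (from 1).

Steps most likely to fail:

- **Step 7 (cascade).** The α-keto radical may be reduced or iodinated instead of forming the boron enolate, and the aldol sets two stereocenters at a hindered tetrasubstituted enolate. Fallback: setting out from 9, run the cyclization in the classical tin hydride mode (Bu3SnH, AIBN, benzene, 80 °C) to give the cis-fused bicyclic ketone F1. Thermodynamic silylation (TMSCl, NaI, Et3N, MeCN) gives the tetrasubstituted trimethylsilyl enol ether F2. MeLi (THF, 0 °C) releases the lithium enolate F3, which is added to chloroacetaldehyde 10 at −78 °C (closed aldol transition state, attack anti to C4) and comes back to the route at 12.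

- **Step 8 (SeO2 oxidation).** Allylic oxidations of isopropenyl groups with selenium dioxide are often low-yielding and can over-oxidize or attack the allylic methine. Fallback: setting out from 12, ene-type allylic chlorination with HOCl made in the flask (Ca(OCl)2, solid CO2, CH2Cl2/H2O, 0 °C) gives the allylic chloride F4. N-methylmorpholine N-oxide in MeCN (Ganem oxidation; the unactivated C2 chloride is left alone) converts it to enal 14, which comes back to the route at the chlorite stage of step 9.

- **Step 10 (oxylactonization).** The catalytic hypoiodite may oxidize elsewhere, or the C1 hydroxyl may compete as nucleophile. Fallback: setting out from 15, TMSOTf/Et3N (CH2Cl2, 0 °C) gives the tris(trimethylsilyl) enol ether F5. Dimethyldioxirane (acetone, −40 °C) then citric acid/MeOH (Rubottom oxidation, oxygen anti to the C7 side chain) gives the C8 β-hydroxy keto acid F6. PPh3/diisopropyl azodicarboxylate (THF, 0 °C; Mitsunobu lactonization with inversion at C8) comes back to the route at 17.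

**Further compounds**
F1 | step 7 | cis-fused bicyclic acetal ketone with C10–H (C10 epimers; C5β–C4, C6β–O, C7 α-isopropenyl) | O=C1C[C@H](C(C)=C)[C@H]2OC(OCC)C[C@H]2C1C
F2 | step 7 | trimethylsilyl enol ether of F1 (C9–OSiMe3, C9=C10) | C[Si](C)(C)OC1C[C@H](C(C)=C)[C@H]2OC(OCC)C[C@H]2C(C)=1
F3 | step 7 | lithium enolate of F1 (C9–OLi, C9=C10) | [Li]OC1C[C@H](C(C)=C)[C@H]2OC(OCC)C[C@H]2C(C)=1
F4 | step 8 | allylic chloride: as 12 with C7 substituent 3-chloroprop-1-en-2-yl | O=C1C[C@H](C(=C)CCl)[C@H]2OC(OCC)C[C@H]2[C@]1(C)[C@H](O)CCl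
F5 | step 10 | tris(trimethylsilyl) derivative of 15: C9 silyl enol ether (C8=C9), silyl ester, C1 silyl ether | C[Si](C)(C)OC1=C[C@H](C(=C)C(=O)O[Si](C)(C)C)[C@H]2OC(OCC)C[C@H]2[C@]1(C)[C@H](O[Si](C)(C)C)CCl
F6 | step 10 | as 15 with hydroxyl at C8 on the β face | O=C1[C@@H](O)[C@H](C(=C)C(=O)O)[C@H]2OC(OCC)C[C@H]2[C@]1(C)[C@H](O)CCl
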